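Assumption: the side chain is numbered C1' (benzylic carbinol), C2' (ester-bearing carbon) and C3' (tertiary carbinol); the target is the (1'R,2'R) isomer carrying a (2R)-2-methylbutanoyl group, and compounds 1, 4, 6 and the Wittig reagent are catalogue items.

**Retrosynthetic overview**
- The C6–C1' bond is made last by a blue-light-driven nickel/chromium aryl addition of 6-bromo-7-methoxycoumarin to a chiral α-acyloxy aldehyde; C1' is set by C2' (Felkin–Anh, reinforced by β-hydroxyl chelation).
- The α-acyloxy aldehyde comes from periodate cleavage of the monoester of a C2-symmetric tetraol; one tartrate carbon leaves with acetone, the other becomes C2'.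
- The tetraol comes from diethyl L-tartrate and MeMgBr; the ester comes from bought (R)-2-methylbutanoic acid and is put on while the two secondary hydroxyls are still equivalent.
- The bromocoumarin comes from 5-bromo-2-hydroxy-4-methoxybenzaldehyde by Wittig olefination and lactonization.
- Ring order: the benzene ring is bought; the pyranone ring is closed first (step 1); no other ring is formed.

**Step 1**
Reactants: 1 5-bromo-2-hydroxy-4-methoxybenzaldehyde
Product: 3 6-bromo-7-methoxy-2H-chromen-2-one, via ethyl (2Z)-3-(5-bromo-2-hydroxy-4-methoxyphenyl)prop-2-enoate 2 (not isolated)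
Conditions: Ph3P=CHCO2Et (1.2 equiv.), PhNEt2, 210 °C, 4 h
Reagents that add atoms: ethyl (triphenylphosphoranylidene)acetate, CCOC(=O)C=P(c1ccccc1)(c1ccccc1)c1ccccc1
Why: Wittig olefination of the salicylaldehyde gives the 2-hydroxycinnamate, which at this temperature isomerizes to the Z form and lactonizes with loss of ethanol (the standard one-pot coumarin synthesis); no stereocenter is involved.

**Step 2**
Reactants: 4 diethyl (2R,3R)-2,3-dihydroxybutanedioate (diethyl L-tartrate)
Product: 5 (3R,4R)-2,5-dimethylhexane-2,3,4,5-tetraol
Conditions: MeMgBr (8 equiv.), THF, 0 °C → reflux, 6 h; aq. NH4Cl, continuous EtOAc extraction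
Reagents that add atoms: methylmagnesium bromide, C[Mg]Br
Why: Exhaustive Grignard addition: after deprotonation of the two hydroxyls each ester takes up two methyl groups, and the two carbinol stereocenters of L-tartrate are carried over untouched.

**Step 3**
Reactants: 5 (3R,4R)-2,5-dimethylhexane-2,3,4,5-tetraol; 6 (2R)-2-methylbutanoic acid
Product: 7 (3R,4R)-2,4,5-trihydroxy-2,5-dimethylhexan-3-yl (2R)-2-methylbutanoate
Conditions: 5 (2.5 equiv.), DIC (1.1 equiv.), DMAP (10 mol %), CH2Cl2/THF 2:1, 0 °C → rt, 16 h; excess 5 recovered
Reagents that add atoms: none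
Why: Steglich esterification: the tertiary hydroxyls do not react and the two secondary hydroxyls are related by the C2 axis, so only one monoester can form (excess 5 suppresses the diester); no stereocenter is made and the α-center of the acid does not epimerize under carbodiimide/DMAP activation.

**Step 4**
Reactants: 7 (3R,4R)-2,4,5-trihydroxy-2,5-dimethylhexan-3-yl (2R)-2-methylbutanoate
Product: 8 (2S)-3-hydroxy-3-methyl-1-oxobutan-2-yl (2R)-2-methylbutanoate
Conditions: NaIO4 on wet SiO2 (1.5 equiv.), CH2Cl2, 0 °C → rt, 1 h; filter, concentrate below 20 °C, use at once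
Reagents that add atoms: none
Why: Malaprade glycol cleavage: the only free vicinal diol (C4–OH/C5–OH) is cut to the aldehyde and acetone under neutral conditions, so the acyloxy-bearing stereocenter (future C2') is untouched; its descriptor changes to S only because the priorities change.

**Step 5**
Reactants: 8 (2S)-3-hydroxy-3-methyl-1-oxobutan-2-yl (2R)-2-methylbutanoate; 3 6-bromo-7-methoxy-2H-chromen-2-one
Product: 9 (1R,2R)-1,3-dihydroxy-1-(7-methoxy-2-oxo-2H-chromen-6-yl)-3-methylbutan-2-yl (2R)-2-methylbutanoate
Conditions: 3 (1.0 equiv.), 8 (1.5 equiv.), [Ru(bpy)3](PF6)2 (2 mol %), NiCl2(neocuproine) (5 mol %), CrCl2 (10 mol %), Hantzsch ester (1.5 equiv.), 2,6-lutidine (1.5 equiv.), degassed DMF, 450 nm LEDs, 20 °C, 24 h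
Reagents that add atoms: none
Why: Proposed new method: a light-driven, chromium-catalytic aryl Nozaki–Hiyama–Kishi addition. Excited [Ru(bpy)3]2+ is reductively quenched by the Hantzsch ester, and the resulting Ru(bpy)3+ (about −1.3 V vs SCE) reduces divalent nickel to zerovalent nickel and trivalent chromium to divalent chromium. Zerovalent nickel inserts into the C–Br bond of 3, the aryl group passes from divalent nickel to trivalent chromium, and the aryl-chromium species adds to the aldehyde of 8. In the Felkin–Anh transition state the C2'–O(acyl) bond lies anti to the incoming aryl, and a six-membered chromium chelate between the carbonyl and the free tertiary hydroxyl favours the same face, so the erythro (1'R) alcohol results. Lutidinium then protonates the chromium alkoxide and closes the cycle. The closest known reaction types are the stoichiometric and electroreductive nickel/chromium Nozaki–Hiyama–Kishi couplings and the photoredox/chromium allylation of aldehydes; what is new is the photochemical triple-catalytic transfer of an aryl group from an aryl bromide and its substrate-controlled use on an α-acyloxy β-hydroxy aldehyde. The ruthenium sensitizer has a low triplet energy (about 46 kcal/mol), so it cannot sensitize [2+2] dimerization of the coumarin.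

**Compound list**
1 | 5-bromo-2-hydroxy-4-methoxybenzaldehyde | COc1cc(O)c(C=O)cc1Br | starting material
2 | ethyl (2Z)-3-(5-bromo-2-hydroxy-4-methoxyphenyl)prop-2-enoate (not isolated) | CCOC(=O)/C=C\c1cc(Br)c(OC)cc1O | intermediate
3 | 6-bromo-7-methoxy-2H-chromen-2-one | COc1cc2oc(=O)ccc2cc1Br | intermediate
4 | diethyl (2R,3R)-2,3-dihydroxybutanedioate (diethyl L-tartrate) | CCOC(=O)[C@H](O)[C@@H](O)C(=O)OCC | starting material
5 | (3R,4R)-2,5-dimethylhexane-2,3,4,5-tetraol | CC(C)(O)[C@H](O)[C@@H](O)C(C)(C)O | intermediate
6 | (2R)-2-methylbutanoic acid | CC[C@@H](C)C(=O)O | starting material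
7 | (3R,4R)-2,4,5-trihydroxy-2,5-dimethylhexan-3-yl (2R)-2-methylbutanoate | CC[C@@H](C)C(=O)O[C@H]([C@@H](O)C(C)(C)O)C(C)(C)O | intermediate
8 | (2S)-3-hydroxy-3-methyl-1-oxobutan-2-yl (2R)-2-methylbutanoate | CC[C@@H](C)C(=O)O[C@H](C=O)C(C)(C)O | intermediate
9 | (1R,2R)-1,3-dihydroxy-1-(7-methoxy-2-oxo-2H-chromen-6-yl)-3-methylbutan-2-yl (2R)-2-methylbutanoate | CC[C@@H](C)C(=O)O[C@H]([C@H](O)c1cc2ccc(=O)oc2cc1OC)C(C)(C)O | target

**Step count and risks**
Total steps: 5. Longest linear sequence: 4 (4 → 5 → 7 → 8 → 9); step 1 supplies the coupling partner 3.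

Most likely to fail, in this order:

Step 5 (the proposed new step). The risks are biaryl formation or loss of bromine from 3, slow aryl transfer from nickel to chromium, a modest erythro/threo ratio, and a shift of the acyl group from O2' to O1' if the medium turns acidic or basic. The fallback uses known chemistry, sets out from 3 (and uses 8) and comes back at 9. Compound 3 is turned into 6-iodo-7-methoxy-2H-chromen-2-one F1 by copper-catalysed aromatic halogen exchange (CuI 5 mol %, NaI 2 equiv., N,N'-dimethylethylenediamine 10 mol %, dioxane, 110 °C). F1 is then joined to 8 in a classical stoichiometric Nozaki–Hiyama–Kishi reaction (CrCl2 4 equiv., NiCl2 1 mol %, DMF, rt, neutral aqueous work-up), which gives 9 with the same Felkin–Anh preference for the erythro alcohol.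

Step 3. The secondary hydroxyls of 5 are flanked by tertiary carbinols, so acylation may be slow, may stop short, or may give some diester. The fallback replaces direct esterification by tin-mediated mono-acylation; it sets out from 5 and 6 and comes back at 7. Compound 5 and Bu2SnO (toluene, reflux, water removal) give the stannylene acetal 2,2'-[(4R,5R)-2,2-dibutyl-1,3,2-dioxastannolane-4,5-diyl]di(propan-2-ol) F2. Acid 6 is turned under neutral conditions into (2R)-2-methylbutanoyl chloride F3 with 1-chloro-N,N,2-trimethylprop-1-en-1-amine (CH2Cl2, 0 °C). F2 and F3 (1.0 equiv., CH2Cl2, 0 °C) then give 7 after aqueous work-up; the stannylene allows only one acyl group to be taken up.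

Step 2. Exhaustive Grignard addition to the unprotected tartrate forms thick alkoxide slurries, and the water-soluble tetraol is hard to separate from magnesium salts. The fallback goes through a protected diester; it sets out from 4 and comes back at 5. Compound 4 with 2,2-dimethoxypropane (TsOH cat., toluene, 80 °C) gives diethyl (4R,5R)-2,2-dimethyl-1,3-dioxolane-4,5-dicarboxylate F4. MeMgBr (5 equiv., THF, 0 °C → rt) turns F4 into 2,2'-[(4R,5R)-2,2-dimethyl-1,3-dioxolane-4,5-diyl]di(propan-2-ol) F5, which is easily extracted. Hydrolysis of the acetonide (80 % aq. AcOH, 50 °C) then gives 5.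

Aldehyde 8 is not stored: it is carried as the crude filtrate of step 4 straight into step 5, or into the fallback coupling.

**Further compounds**
F1 | step 5 | 6-iodo-7-methoxy-2H-chromen-2-one | COc1cc2oc(=O)ccc2cc1I
F2 | step 3 | 2,2'-[(4R,5R)-2,2-dibutyl-1,3,2-dioxastannolane-4,5-diyl]di(propan-2-ol) | CC(C)(O)[C@@H]1O[Sn](CCCC)(CCCC)O[C@H]1C(C)(C)O
F3 | step 3 | (2R)-2-methylbutanoyl chloride | CC[C@@H](C)C(Cl)=O
F4 | step 2 | diethyl (4R,5R)-2,2-dimethyl-1,3-dioxolane-4,5-dicarboxylate | CCOC(=O)[C@@H]1OC(C)(C)O[C@H]1C(=O)OCC
F5 | step 2 | 2,2'-[(4R,5R)-2,2-dimethyl-1,3-dioxolane-4,5-diyl]di(propan-2-ol) | CC(C)(O)[C@@H]1OC(C)(C)O[C@H]1C(C)(C)O
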